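All runs are calculated from invented constants.

The pitfall in repeating this run is to watch the percent of J, see it flatten, and take that for the end of the flask.

| flask | J | Q | remark | time |
|---|---|---|---|---|
| Friday's | 0.046 M (fed, over 4.0 h) | 0.064 M | run made earlier |  |
| Sunday's | 0.046 M (fed, over 4.0 h) | 0.10 M | run made earlier |  |
| Monday's | 0.069 M (fed, over 4.0 h) | 0.046 M | run made earlier |  |
| flask | 0.046 M (fed, over 4.0 h) | 0.0460 M |  | 5.0 d |

| run | time / d | J / % | Z / % |
|---|---|---|---|
| Friday's | 0.500 | 88.6 | 12.1 |
| Friday's | 1.25 | 81.5 | 19.4 |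
| Friday's | 2.50 | 76.2 | 24.0 |
| Friday's | 4.00 | 73.7 | 25.9 |
| Sunday's | 1.04 | 79.5 | 21.1 |
| Sunday's | 2.08 | 74.7 | 26.7 |
| Sunday's | 3.00 | 71.6 | 28.8 |
| Sunday's | 4.00 | 69.3 | 29.4 |
| Monday's | 0.500 | 90.3 | 9.6 |
| Monday's | 1.25 | 84.8 | 14.9 |
| Monday's | 2.50 | 82.6 | 18.0 |
| Monday's | 4.00 | 79.4 | 20.1 |

(each reading ± 0.5 percentage points)

- steps under discussion: J + Q -> X + Z; 2 Q -> L; Q + X <-> D
- the earlier runs do not show how much of Q is bound; that part of a forecast is a guess

* part of the J that has reacted at 5.0 d
* share of the unused Q that is free and not bound as D, at 5.0 d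

Two chemists argue over the new flask. The first sees Q burning away, two Q to L, and notes that “raising Q barely helps”. That is the forecast: c 23.5%, fr 35%, the second admittedly a guess.

The second chemist sees Q pairing with X to give D, in balance at every moment, and takes Q in D as unable to react. So she follows the log of J charged over J left. Friday's run reaches 0.305 at 4.00 d. Monday's reaches 0.231, less than Friday's.

The new flask has Friday's J and Monday's Q, so she places it midway. Friday's late slope adds 0.0222 for the last day. That gives 0.290 as the flask's dose, the log of J charged over J left, which in the pseudo-first-order view grows in step with the sum of free Q over time.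

Her dose means c of 25.2%, above the forecast. The readings show nothing of fr. But X grows with Z, and bound over free Q rises with free X, so she expects fr below 35%.

    J + Q → X + Z (k = 0.480 L mol⁻¹ h⁻¹)
    2 Q → L (k = 1.40 L mol⁻¹ h⁻¹)
    Q + X ⇌ D, settled at all times (K = 370 L mol⁻¹)

The flask gives c 24.9% and fr 25.8%. The free share fell on the way there, from 77.9% after 0.500 d to 35.8% after 2.50 d. The flask's c is a dose of 0.286. The neighbour flask with 0.11 M of J uses 17.6% of its J, which is a dose of 0.194, smaller than the flask's.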